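**Plan**

Core locants, used for the same atoms in every intermediate: C1 prenyl bridgehead, C2–C3–C4 enolised diketone bridge, C5 methyl bridgehead, C6 CH2, C7 prenyl CH, C8 CMe2, C9 bridging C=O.
Cuts, in retrosynthetic order: C3–acyl; the C7 side chain at CH2–CH= (B-alkyl Suzuki on a C7 methylidene); C5–CH3; C5–C6 (moved back to C9–C6, a temporary cyclopentane); then C1–C2 and C5–C9 together, leaving a cyclopentanone enolate and diketene.
Enabling feature: ring C1–C2–C3–C4–C5–C9 is a cyclic 1,3,5-tricarbonyl array, so a ketone enolate (nucleophilic C1, electrophilic C9) and diketene as an acetoacetyl unit (electrophilic C2, nucleophilic C5) close it in one Claisen–aldol event.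
Forward order: cyclopentane ring (C9, C1, C8, C7, C6) from the chiral pool → six-membered ring C1–C5/C9 by annulation → oxidative 1,2-shift of C6 from C9 to C5 turns the 5/6-fused bicycle into the bicyclo[3.3.1]nonane → C5 methyl, C7 prenyl, C3 isobutyryl.
Stereochemistry: (S)-allethrolone supplies a C7 silyloxy centre that steers the annulation (C1, C9) and hence C5; this carbinol is then erased (ketone → methylidene) and C7 is re-set by exo-face hydroboration, which places the new side chain endo, cis to the C2–C4 bridge.

Key step: step 4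

Remark: (S)-allethrolone (1) is taken as purchased in enantiopure form; if only the racemate is at hand it is resolved beforehand by lipase-mediated acylation.

**Route**

Step 1
Reactants: 1 (S)-allethrolone
Product: 2 TBS ether of (S)-allethrolone
Conditions: TBSCl, imidazole, DMF, 0 °C → rt
Reagents that add atoms: tert-butyldimethylsilyl chloride, CC(C)(C)[Si](C)(C)Cl
Why: Silylation of the secondary allylic alcohol (silyl ether protection) leaves the stereocentre untouched and installs the bulky group that later directs the annulation.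

Step 2
Reactants: 2 TBS ether of (S)-allethrolone
Product: 3 2-prenyl enone
Conditions: 2-methylbut-2-ene (excess), RuCl2(=CHPh)(H2IMes)(PCy3) (second-generation Grubbs catalyst, 3 mol %), CH2Cl2, 40 °C
Reagents that add atoms: 2-methylbut-2-ene, CC=C(C)C
Why: Olefin cross-metathesis converts the monosubstituted allyl terminus into the prenyl group, while the tetrasubstituted enone alkene is inert to the ruthenium carbene.

Step 3
Reactants: 3 2-prenyl enone
Product: 4 trimethylsilyl enol ether
Conditions: MeMgBr, CuBr·SMe2 (10 mol %), TMSCl, HMPA, THF, −78 → −40 °C; Et3N work-up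
Reagents that add atoms: methylmagnesium bromide, C[Mg]Br; chlorotrimethylsilane, C[Si](C)(C)Cl
Why: TMSCl/HMPA-accelerated copper-catalysed conjugate addition puts the second methyl on C8 (gem-dimethyl, no new stereocentre) and traps the C9=C1 enolate regiospecifically as its silyl enol ether, so the β-silyloxy side (C6) is never enolised.

Step 4
Reactants: 4 trimethylsilyl enol ether; 5 diketene
Product: 8 cis-fused hydroxy diketone, via lithium enolate 6 (not isolated), via ring-opened acyl enolate 7 (not isolated)
Conditions: MeLi, THF, 0 °C; then diketene, −78 → −20 °C; AcOH quench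
Reagents that add atoms: methyllithium, C[Li] (its lithium is carried only by 6 and 7; no atom of it remains in 8)
Why: Methyllithium cleaves the O–Si bond of 4 to give the regiodefined lithium enolate 6, whose carbon C1 opens diketene at the acyl carbon (C-acylation driven by release of β-lactone strain), forming C1–C2 and releasing the terminal methyl-ketone enolate 7 next to the ring carbonyl. Before proton transfer can intervene, this enolate carbon (C5) adds to the cyclopentanone carbonyl C9 in a 6-(enolendo)-exo-trig aldol closure, forming C5–C9 and the cyclohexane-1,3-dione ring. The closest known reaction type is the diketene annulation of lithium enolates of α-substituted cyclopentanones (tandem Claisen acylation–aldol addition). C1 is set by approach of diketene to the enolate face anti to the bulky C7 silyl ether, relayed through the gem-dimethyl carbon, and C9 follows from C1 because the three-atom tether can deliver C5 only to the same face, giving the cis ring fusion. The step needs C- over O-acylation at a hindered, fully substituted enolate carbon and no enolate equilibration toward C6, which would expel the β-silyloxy group. A lithium enolate in THF without polar additives at low temperature and the fixed regiochemistry inherited from 4 secure both; any diastereomer from syn attack is removed by chromatography at this stage.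

Step 5
Reactants: 8 cis-fused hydroxy diketone
Product: 9 vinylogous methyl ester
Conditions: TMSCHN2, MeOH/toluene, 0 °C → rt
Reagents that add atoms: (trimethylsilyl)diazomethane, C[Si](C)(C)C=[N+]=[N-]
Why: O-methylation of the vinylogous acid with a diazoalkane under neutral conditions (no dehydration or retro-aldol of the β-hydroxy ketone) is expected at the less hindered C4 oxygen, remote from the quaternary C1, and the minor C2–O-methyl isomer is removed by chromatography.

Step 6
Reactants: 9 vinylogous methyl ester
Product: 11 bicyclo[3.3.1]nonenedione silyl ether, via C5 iodane 10 (not isolated)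
Conditions: PhI(OAc)2, KOH, MeOH, −10 → 0 °C
Reagents that add atoms: (diacetoxyiodo)benzene, CC(=O)OI(OC(C)=O)c1ccccc1, and methanol, CO (iodine, phenyl and methoxy are carried only by 10)
Why: Oxidative semipinacol ring expansion with a λ3-iodane: the extended enolate formed reversibly by methoxide is captured at C5 by PhI(OMe)2 (axial attack anti to the axial C9–C6 bond) to give 10, and the C9 alkoxide then pushes the antiperiplanar C9–C6 bond onto C5 with loss of iodobenzene (1,2-alkyl shift with inversion at C5), creating the bridging C9 ketone and the C5 stereocentre, whose configuration is fixed by C1 because C6 can only bridge on one face.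

Step 7
Reactants: 11 bicyclo[3.3.1]nonenedione silyl ether
Product: 12 C5-methyl bicycle
Conditions: LiN(iPr)2 (LDA), THF, −78 °C; MeI, −78 → 0 °C
Reagents that add atoms: iodomethane, CI
Why: Bridgehead lithiation–alkylation: the C5–H, flanked by the C9 ketone and the lithium-coordinating C4 enol ether oxygen, is expected to be removed at −78 °C in preference to the vinylic C3–H, and the pyramidal bridgehead carbanion is methylated with retention, the only geometry the bicycle allows.

Step 8
Reactants: 12 C5-methyl bicycle
Product: 13 C7 alcohol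
Conditions: Bu4NF, AcOH, THF, rt → 45 °C
Reagents that add atoms: none
Why: Fluoride-mediated desilylation buffered with acetic acid frees the hindered C7 alcohol without base-induced retro-Claisen cleavage of the non-enolisable β-dicarbonyl array.

Step 9
Reactants: 13 C7 alcohol
Product: 14 C7 ketone
Conditions: Dess–Martin periodinane, CH2Cl2, 0 °C → rt
Reagents that add atoms: none
Why: Dess–Martin oxidation gives the C7 ketone under near-neutral conditions, deliberately erasing the temporary stereocentre, while the trisubstituted alkene and the enol ether are untouched.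

Step 10
Reactants: 14 C7 ketone
Product: 15 C7 methylidene compound
Conditions: Ph3PCH3Br, KOtBu, THF, 0 → 50 °C
Reagents that add atoms: methyltriphenylphosphonium bromide (as its ylide), C[P+](c1ccccc1)(c1ccccc1)c1ccccc1.[Br-]
Why: Wittig methylenation should occur only at the C7 ketone, because the C9 ketone is flanked by two quaternary bridgeheads and the C2 carbonyl is a vinylogous ester.

Step 11
Reactants: 15 C7 methylidene compound
Product: 17 diprenyl vinylogous ester, via alkylborane 16 (not isolated)
Conditions: 9-BBN dimer, THF, 0 °C → rt; then 1-bromo-2-methylprop-1-ene, Pd(dppf)Cl2 (5 mol %), AsPh3, K3PO4 (aq), DMF, 50 °C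
Reagents that add atoms: 1-bromo-2-methylprop-1-ene, CC(C)=CBr; 9-borabicyclo[3.3.1]nonane, B1C2CCCC1CCC2 (its boron is carried only by 16)
Why: Hydroboration followed by B-alkyl Suzuki–Miyaura coupling: 9-BBN reacts with the 1,1-disubstituted alkene far faster than with the trisubstituted prenyl alkene and approaches from the open exo face (the endo face is covered by the C2–C3–C4 bridge), so hydrogen is delivered exo to C7 and the CH2–B group ends endo (7R), and the coupling then completes the prenyl group without touching that centre.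

Step 12
Reactants: 17 diprenyl vinylogous ester
Product: 18 C3-isobutyryl vinylogous ester
Conditions: lithium 2,2,6,6-tetramethylpiperidide (from 2,2,6,6-tetramethylpiperidine, n-BuLi), THF, −78 °C; i-PrCOCl, −78 → −40 °C
Reagents that add atoms: 2-methylpropanoyl chloride, CC(C)C(=O)Cl
Why: α-Lithiation of the β-alkoxy enone at C3, the only acidic C–H left, by the hindered amide base followed by C-acylation with the acid chloride installs the isobutyryl group.

Step 13
Reactants: 18 C3-isobutyryl vinylogous ester
Product: 19 target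
Conditions: LiOH, H2O/1,4-dioxane, 90 °C; then aq. HCl
Reagents that add atoms: lithium hydroxide, [Li+].[OH-] (its oxygen replaces the methoxy group at C4)
Why: Conjugate addition–elimination of hydroxide at C4, activated by the two flanking acyl groups, cleaves the vinylogous methyl ester to the enolised β-triketone without affecting any stereocentre.

**Compound list**

1 | (S)-allethrolone, (4S)-4-hydroxy-3-methyl-2-(prop-2-en-1-yl)cyclopent-2-en-1-one | C=CCC1=C(C)[C@@H](O)CC1=O | starting material
2 | (4S)-4-[(tert-butyldimethylsilyl)oxy]-3-methyl-2-(prop-2-en-1-yl)cyclopent-2-en-1-one | C=CCC1=C(C)[C@@H](O[Si](C)(C)C(C)(C)C)CC1=O | intermediate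
3 | (4S)-4-[(tert-butyldimethylsilyl)oxy]-3-methyl-2-(3-methylbut-2-en-1-yl)cyclopent-2-en-1-one | CC(C)=CCC1=C(C)[C@@H](O[Si](C)(C)C(C)(C)C)CC1=O | intermediate
4 | (4S)-4-[(tert-butyldimethylsilyl)oxy]-3,3-dimethyl-2-(3-methylbut-2-en-1-yl)-1-[(trimethylsilyl)oxy]cyclopent-1-ene | CC(C)=CCC1=C(O[Si](C)(C)C)C[C@H](O[Si](C)(C)C(C)(C)C)C1(C)C | intermediate
5 | diketene, 4-methylideneoxetan-2-one | C=C1CC(=O)O1 | starting material
6 | lithium (4S)-4-[(tert-butyldimethylsilyl)oxy]-3,3-dimethyl-2-(3-methylbut-2-en-1-yl)cyclopent-1-en-1-olate | CC(C)=CCC1=C(O[Li])C[C@H](O[Si](C)(C)C(C)(C)C)C1(C)C | intermediate (not isolated)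
7 | terminal lithium enolate of (2R,4S)-4-[(tert-butyldimethylsilyl)oxy]-3,3-dimethyl-2-(3-methylbut-2-en-1-yl)-2-(3-oxobutanoyl)cyclopentan-1-one, acyl group trans to the silyloxy group | CC(C)=CC[C@]1(C(=O)CC(=C)O[Li])C(=O)C[C@H](O[Si](C)(C)C(C)(C)C)C1(C)C | intermediate (not isolated)
8 | (1R,6S,8S)-8-[(tert-butyldimethylsilyl)oxy]-6-hydroxy-9,9-dimethyl-1-(3-methylbut-2-en-1-yl)bicyclo[4.3.0]nonane-2,4-dione, cis-fused, with the C1 side chain, 6-OH and 8-silyloxy on one face (bicyclo[4.3.0] locants 6, 7, 8, 9 are core atoms C9, C6, C7, C8; drawn as the diketone, largely enolised) | CC(C)=CC[C@]12C(=O)CC(=O)C[C@@]1(O)C[C@H](O[Si](C)(C)C(C)(C)C)C2(C)C | intermediate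
9 | (1R,6S,8S)-8-[(tert-butyldimethylsilyl)oxy]-6-hydroxy-4-methoxy-9,9-dimethyl-1-(3-methylbut-2-en-1-yl)bicyclo[4.3.0]non-3-en-2-one | CC(C)=CC[C@]12C(=O)C=C(OC)C[C@@]1(O)C[C@H](O[Si](C)(C)C(C)(C)C)C2(C)C | intermediate
10 | (1R,5R,6R,8S)-8-[(tert-butyldimethylsilyl)oxy]-6-hydroxy-4-methoxy-5-[methoxy(phenyl)-λ3-iodanyl]-9,9-dimethyl-1-(3-methylbut-2-en-1-yl)bicyclo[4.3.0]non-3-en-2-one, C–I bond anti to the ring-fusion bond to the cyclopentane CH2 | CC(C)=CC[C@]12C(=O)C=C(OC)[C@H](I(OC)c3ccccc3)[C@@]1(O)C[C@H](O[Si](C)(C)C(C)(C)C)C2(C)C | intermediate (not isolated)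
11 | (1S,5R,7S)-7-[(tert-butyldimethylsilyl)oxy]-4-methoxy-8,8-dimethyl-1-(3-methylbut-2-en-1-yl)bicyclo[3.3.1]non-3-ene-2,9-dione, 7-silyloxy exo (anti to the C2–C4 bridge) | CC(C)=CC[C@]12C(=O)C=C(OC)[C@H](C1=O)C[C@H](O[Si](C)(C)C(C)(C)C)C2(C)C | intermediate
12 | (1S,5R,7S)-7-[(tert-butyldimethylsilyl)oxy]-4-methoxy-5,8,8-trimethyl-1-(3-methylbut-2-en-1-yl)bicyclo[3.3.1]non-3-ene-2,9-dione | CC(C)=CC[C@]12C(=O)C=C(OC)[C@](C)(C1=O)C[C@H](O[Si](C)(C)C(C)(C)C)C2(C)C | intermediate
13 | (1S,5R,7S)-7-hydroxy-4-methoxy-5,8,8-trimethyl-1-(3-methylbut-2-en-1-yl)bicyclo[3.3.1]non-3-ene-2,9-dione | CC(C)=CC[C@]12C(=O)C=C(OC)[C@](C)(C1=O)C[C@H](O)C2(C)C | intermediate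
14 | (1S,5R)-4-methoxy-5,8,8-trimethyl-1-(3-methylbut-2-en-1-yl)bicyclo[3.3.1]non-3-ene-2,7,9-trione | CC(C)=CC[C@]12C(=O)C=C(OC)[C@](C)(C1=O)CC(=O)C2(C)C | intermediate
15 | (1S,5R)-4-methoxy-5,8,8-trimethyl-7-methylidene-1-(3-methylbut-2-en-1-yl)bicyclo[3.3.1]non-3-ene-2,9-dione | CC(C)=CC[C@]12C(=O)C=C(OC)[C@](C)(C1=O)CC(=C)C2(C)C | intermediate
16 | (1S,5R,7R)-7-[(9-borabicyclo[3.3.1]nonan-9-yl)methyl]-4-methoxy-5,8,8-trimethyl-1-(3-methylbut-2-en-1-yl)bicyclo[3.3.1]non-3-ene-2,9-dione, boryl-methyl group endo | CC(C)=CC[C@]12C(=O)C=C(OC)[C@](C)(C1=O)C[C@@H](CB3C4CCCC3CCC4)C2(C)C | intermediate (not isolated)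
17 | (1S,5R,7R)-4-methoxy-5,8,8-trimethyl-1,7-bis(3-methylbut-2-en-1-yl)bicyclo[3.3.1]non-3-ene-2,9-dione, 7-prenyl endo | CC(C)=CC[C@]12C(=O)C=C(OC)[C@](C)(C1=O)C[C@@H](CC=C(C)C)C2(C)C | intermediate
18 | (1R,5R,7R)-4-methoxy-5,8,8-trimethyl-1,7-bis(3-methylbut-2-en-1-yl)-3-(2-methylpropanoyl)bicyclo[3.3.1]non-3-ene-2,9-dione | CC(C)=CC[C@]12C(=O)C(C(=O)C(C)C)=C(OC)[C@](C)(C1=O)C[C@@H](CC=C(C)C)C2(C)C | intermediate
19 | (1R,5R,7R)-4-hydroxy-5,8,8-trimethyl-1,7-bis(3-methylbut-2-en-1-yl)-3-(2-methylpropanoyl)bicyclo[3.3.1]non-3-ene-2,9-dione (CNP0265287.1) | CC(C)=CC[C@@H]1C[C@@]2(C)C(=O)[C@](CC=C(C)C)(C(=O)C(C(=O)C(C)C)=C2O)C1(C)C | target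

**Step count and risks**

Total steps: 13. Longest linear sequence: 13 steps, from 1.

Most likely to fail, riskiest first:

Step 4. The fully substituted enolate carbon, flanked by the gem-dimethyl carbon, may be acylated on oxygen instead of carbon, may be approached from the face syn to the silyl ether, or the terminal enolate may be quenched by proton transfer before it closes onto C9. The fallback sets out from 4 and comes back at 8. Acetylketene, generated thermally from 2,2,6-trimethyl-4H-1,3-dioxin-4-one in toluene at 110 °C in the presence of 4, should undergo a hetero-Diels–Alder cycloaddition with the silyl enol ether. This makes the C1–C2 bond through a neutral pericyclic path that can only acylate carbon, and gives the silyl ketal cycloadduct F1. Mild hydrolysis (citric acid, THF/H2O) unmasks the triketone F2. LiN(iPr)2 (2.2 equiv, THF, −78 → 0 °C) then forms the 1,3-diketone dianion, whose terminal carbon closes onto C9 in an aldol addition to give 8.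

Step 6. The wrong bond may shift (C9–C1, giving ring contraction), the C9 alkoxide may close an epoxide, or the solvent may capture the iodane, instead of migration of the primary carbon C6. The fallback sets out from 9 and comes back at 11, and separates installation of the leaving group from the shift. Double silylation (TMSOTf, Et3N, CH2Cl2) gives the 2-silyloxy diene bis(silyl ether) F3. NBS (THF, −78 °C) brominates the diene terminus C5 to give the γ-bromo enone silyl ether F4, whose C5 epimers can be separated so that the one with C–Br anti to C9–C6 is taken on. AgBF4 with 2,6-di-tert-butylpyridine (CH2Cl2, −40 °C) then abstracts bromide, the silyl ether oxygen drives the 1,2-shift of C6, and loss of the silyl group gives 11.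

Step 3. The 1,4-addition at the tetrasubstituted β-carbon next to the silyloxy-bearing carbon may be slow, allowing 1,2-addition to the carbonyl or reductive loss of the γ-silyloxy group. The fallback sets out from 3 and comes back at 4. Corey–Chaykovsky cyclopropanation (Me3S(O)I, NaH, DMSO) anti to the silyl ether gives the cyclopropyl ketone F5. Dissolving-metal reduction (Li, liquid NH3, THF, −78 °C) cleaves the external cyclopropane bond C1–CH2 that overlaps with the carbonyl π system, which turns the CH2 into the second C8 methyl and leaves the C1 enolate. Silylation (TMSCl, Et3N) of this enolate gives 4.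

Further compounds
F1 | step 4 | hetero-Diels–Alder adduct of 4 with acetylketene: cis-fused 2-methyl-2,3-dihydro-4H-pyran-4-one silyl ketal (ring O and OSiMe3 on C9, C2 carbonyl on C1) | CC(C)=CC[C@]12C(=O)C=C(C)O[C@@]1(O[Si](C)(C)C)C[C@H](O[Si](C)(C)C(C)(C)C)C2(C)C
F2 | step 4 | (2R,4S)-4-[(tert-butyldimethylsilyl)oxy]-3,3-dimethyl-2-(3-methylbut-2-en-1-yl)-2-(3-oxobutanoyl)cyclopentan-1-one | CC(C)=CC[C@]1(C(=O)CC(C)=O)C(=O)C[C@H](O[Si](C)(C)C(C)(C)C)C1(C)C
F3 | step 6 | bis(trimethylsilyl) derivative of 9: C2 silyl dienol ether (C2=C3, C4=C5) and C9 silyl ether | CC(C)=CC[C@]12C(O[Si](C)(C)C)=CC(OC)=C[C@@]1(O[Si](C)(C)C)C[C@H](O[Si](C)(C)C(C)(C)C)C2(C)C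
F4 | step 6 | C5 bromide of 9 as its C9 trimethylsilyl ether, C–Br anti to C9–C6 | CC(C)=CC[C@]12C(=O)C=C(OC)[C@H](Br)[C@@]1(O[Si](C)(C)C)C[C@H](O[Si](C)(C)C(C)(C)C)C2(C)C
F5 | step 3 | 4-[(tert-butyldimethylsilyl)oxy]-5-methyl-1-(3-methylbut-2-en-1-yl)bicyclo[3.1.0]hexan-2-one, cyclopropane CH2 anti to the silyloxy group | CC(C)=CC[C@@]12C[C@]1(C)[C@@H](O[Si](C)(C)C(C)(C)C)CC2=O
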